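**Retrosynthetic overview**
1. Feature: ring A is labelled C1 (2-methoxyphenethyl chain), C2 (bond to ring B), C3=O, C4–CH3, C5–OH, C6=O. The run C3–C4(CH3)–C5–C6 matches, atom for atom, the ester carbon, the methyl-bearing α-carbon, the ketone carbon and the terminal CH3 of methyl 2-methylacetoacetate. C1=C2 is a two-carbon unit at the alkyne oxidation level.
2. End game (ring B: B1 link, B2 phenethyl, B3=O, B4–OH, B5–CH3, B6=O): target ⇒ B4 methoxyquinone (hydrolysis) ⇒ trimethoxy ring B (oxidative demethylation at B3/B6) ⇒ ring A resorcinol (oxidation at C6–H, para to C3–OH).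
3. Key disconnection: ring A resorcinol ⇒ bis(silyloxy)diene of the keto ester plus the nitroalkene ArB–C(NO2)=CH–CH2CH2Ar. Bonds C6–C1 and C2–C3 form, then HNO2 and MeOH are lost.
4. Nitroalkene ⇒ Henry addition and dehydration of the ring B arylnitromethane with 3-(2-methoxyphenyl)propanal. Arylnitromethane ⇒ Pd coupling of MeNO2 with the ring B bromide. The bromide comes from symmetric 3,5-dimethoxy-4-methylbenzaldehyde by olefination, hydrogenation, bromination, methoxylation (which supplies the missing B3 oxygen) and bromination at B1.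
5. Ring order: ring B and both terminal benzene rings are bought. Ring A is the only ring built.

Key step: step 13

Remark: the target SMILES carries no stereocentre and no descriptor for the hindered ring A–ring B axis, so the axis is taken as uncontrolled (racemic) and no step has to set configuration. ArB = 2,4,5-trimethoxy-3-methyl-6-(2-phenylethyl)phenyl.

**Step 1**
Reactants: 1 3,5-dimethoxy-4-methylbenzaldehyde; 2 diethyl benzylphosphonate
Product: 3 1,3-dimethoxy-2-methyl-5-[(E)-2-phenylethenyl]benzene
Conditions: KOtBu (1.2 equiv), THF, 0 °C to rt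
Reagents that add atoms: none
Why: Horner–Wadsworth–Emmons olefination: the benzylic phosphonate anion adds to the non-enolisable aldehyde and eliminates phosphate to give the E-stilbene, whose geometry is erased in step 2.

**Step 2**
Reactants: 3 1,3-dimethoxy-2-methyl-5-[(E)-2-phenylethenyl]benzene
Product: 4 1,3-dimethoxy-2-methyl-5-(2-phenylethyl)benzene
Conditions: H2 (1 atm), 10% Pd/C, EtOAc, rt
Reagents that add atoms: none
Why: Heterogeneous catalytic hydrogenation saturates the conjugated C=C at ambient pressure and leaves the aryl methyl ethers and benzene rings alone.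

**Step 3**
Reactants: 4 1,3-dimethoxy-2-methyl-5-(2-phenylethyl)benzene
Product: 5 2-bromo-3,5-dimethoxy-4-methyl-1-(2-phenylethyl)benzene
Conditions: NBS (1.0 equiv), MeCN, 0 °C, dark
Reagents that add atoms: N-bromosuccinimide, O=C1CCC(=O)N1Br
Why: Electrophilic aromatic bromination: the two free positions of the dimethoxy ring are equivalent by symmetry and each lies ortho to one and para to the other methoxy group, the phenyl ring is far less activated, and the first bromine slows a second attack, so one equivalent of NBS should give a single monobromide.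

**Step 4**
Reactants: 5 2-bromo-3,5-dimethoxy-4-methyl-1-(2-phenylethyl)benzene
Product: 6 1,3,4-trimethoxy-2-methyl-5-(2-phenylethyl)benzene
Conditions: NaOMe (5 equiv, in MeOH), CuBr (20 mol %), DMF, 110 °C
Reagents that add atoms: sodium methoxide, C[O-].[Na+]
Why: Ullmann-type copper-catalysed C–O coupling of an aryl bromide with methoxide, the standard way to turn ortho-flanked bromo(methoxy)toluenes into the next higher polymethoxyarene, puts in the oxygen that becomes the B3 carbonyl.

**Step 5**
Reactants: 6 1,3,4-trimethoxy-2-methyl-5-(2-phenylethyl)benzene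
Product: 7 1-bromo-2,4,5-trimethoxy-3-methyl-6-(2-phenylethyl)benzene
Conditions: NBS (1.05 equiv), MeCN, 0 °C to rt, dark
Reagents that add atoms: N-bromosuccinimide, O=C1CCC(=O)N1Br
Why: Electrophilic aromatic bromination at the only C–H left on the trimethoxy ring (B1, ortho to the B6 and para to the B4 methoxy group), run in a polar solvent in the dark so that the ionic path outruns benzylic radical bromination.

**Step 6**
Reactants: 7 1-bromo-2,4,5-trimethoxy-3-methyl-6-(2-phenylethyl)benzene; 8 nitromethane (10 equiv)
Product: 9 1,2,4-trimethoxy-3-methyl-5-(nitromethyl)-6-(2-phenylethyl)benzene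
Conditions: Pd2(dba)3 (2.5 mol %), XPhos (6 mol %), K3PO4 (1.2 equiv), 1,4-dioxane, 80 °C; aq NH4Cl
Reagents that add atoms: none
Why: Palladium-catalysed cross-coupling of an aryl bromide with the nitromethane anion (nitronate α-arylation): zerovalent palladium carrying the bulky biaryl phosphine inserts into hindered electron-rich C–Br bonds, and the two ortho groups speed reductive elimination and block a second arylation.

**Step 7**
Reactants: 10 3-(2-methoxyphenyl)propanoic acid
Product: 11 3-(2-methoxyphenyl)propan-1-ol
Conditions: BH3·THF (1.5 equiv), THF, 0 °C to rt; H2O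
Reagents that add atoms: none
Why: Borane reduction of a carboxylic acid through the acyloxyborane goes to the primary alcohol and does not touch the anisole ring.

**Step 8**
Reactants: 11 3-(2-methoxyphenyl)propan-1-ol
Product: 12 3-(2-methoxyphenyl)propanal
Conditions: TEMPO (10 mol %), PhI(OAc)2 (1.1 equiv), CH2Cl2, rt
Reagents that add atoms: none
Why: Oxoammonium (TEMPO) oxidation with PhI(OAc)2 as terminal oxidant stops at the aldehyde because no water is present to form the hydrate.

**Step 9**
Reactants: 9 1,2,4-trimethoxy-3-methyl-5-(nitromethyl)-6-(2-phenylethyl)benzene; 12 3-(2-methoxyphenyl)propanal (1.5 equiv)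
Product: 13 4-(2-methoxyphenyl)-1-nitro-1-[2,4,5-trimethoxy-3-methyl-6-(2-phenylethyl)phenyl]butan-2-ol (racemic, both diastereomers)
Conditions: DBU (20 mol %), THF, 0 °C
Reagents that add atoms: none
Why: Henry (nitroaldol) addition: the acidic benzylic nitro compound is deprotonated by catalytic DBU and the nitronate adds to the unhindered aliphatic aldehyde, the two new stereocentres being formed without control because both are erased in step 10.

**Step 10**
Reactants: 13 4-(2-methoxyphenyl)-1-nitro-1-[2,4,5-trimethoxy-3-methyl-6-(2-phenylethyl)phenyl]butan-2-ol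
Product: 15 1-[(1E)-4-(2-methoxyphenyl)-1-nitrobut-1-en-1-yl]-2,4,5-trimethoxy-3-methyl-6-(2-phenylethyl)benzene, via methanesulfonate 14 (not isolated)
Conditions: MsCl (1.3 equiv), Et3N (3 equiv), CH2Cl2, −10 to 0 °C
Reagents that add atoms: none
Why: Mesylation followed by E1cB elimination through the benzylic nitronate, the usual dehydration of nitroaldols; the E isomer (chain trans to nitro, cis to the twisted aryl) should prevail because it keeps the nitro group coplanar with the alkene, and the geometry no longer matters after step 13.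

**Step 11**
Reactants: 16 methyl 2-methyl-3-oxobutanoate (methyl 2-methylacetoacetate)
Product: 17 methyl 2-methyl-3-(trimethylsilyloxy)but-2-enoate (E/Z mixture)
Conditions: Me3SiCl (1.5 equiv), Et3N (1.6 equiv), hexane, rt
Reagents that add atoms: chlorotrimethylsilane, C[Si](C)(C)Cl
Why: O-silylation of the enolisable β-keto ester with Me3SiCl/Et3N gives the silyl enol ether, either geometry of which leads to the same diene.

**Step 12**
Reactants: 17 methyl 2-methyl-3-(trimethylsilyloxy)but-2-enoate
Product: 18 1-methoxy-2-methyl-1,3-bis(trimethylsilyloxy)buta-1,3-diene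
Conditions: LiN(iPr)2 (1.2 equiv), THF, −78 °C; Me3SiCl (1.3 equiv), −78 °C to rt
Reagents that add atoms: chlorotrimethylsilane, C[Si](C)(C)Cl
Why: Vinylogous (γ) deprotonation of the β-silyloxy enoate at the terminal CH3 by the lithium amide and O-silylation of the ester dienolate is the standard second stage in making 1-alkoxy-1,3-bis(silyloxy)butadienes.

**Step 13**
Reactants: 15 1-[(1E)-4-(2-methoxyphenyl)-1-nitrobut-1-en-1-yl]-2,4,5-trimethoxy-3-methyl-6-(2-phenylethyl)benzene; 18 1-methoxy-2-methyl-1,3-bis(trimethylsilyloxy)buta-1,3-diene (3 equiv)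
Product: 21 4-[2,4,5-trimethoxy-3-methyl-6-(2-phenylethyl)phenyl]-5-[2-(2-methoxyphenyl)ethyl]-2-methylbenzene-1,3-diol (ring A resorcinol), via nitrocyclohexene cycloadduct 19 (not isolated), via bis(trimethylsilyl) ether 20 (not isolated)
Conditions: PhMe (1 M), sealed tube, 120 °C; evaporate; 1 M HCl, THF, rt
Reagents that add atoms: none
Why: Diels–Alder reaction of a 1,1,3-trioxygenated diene with a nitroalkene, the known route from silyloxydienes and nitroalkenes to phenols by thermal loss of nitrous acid: the CH2 terminus of 18 (future C6, largest HOMO coefficient) bonds to the chain-bearing β-carbon of 15 (C1, largest LUMO coefficient) and the ketene acetal carbon (C3) bonds to the nitro-bearing carbon (C2), either in one asynchronous event or through a nitronate/oxocarbenium zwitterion. Ring A thereby closes as a six-membered carbocycle in the [4+2] mode (in the stepwise reading, a 6-(enolexo)-exo-trig attack of the nitronate carbon on the oxocarbenium carbon). Suprafacial addition to the E-alkene places C1–H cis to the tertiary benzylic nitro group in 19, the geometry required for thermal syn elimination of HNO2, after which 1,4-loss of methanol (C3–OMe, C6–H) aromatises to 20 and dilute acid removes the silyl groups. The selectivity needed is regiochemical and is secured by the polarisation that the nitro group imposes on C1=C2, so the methyl group ends between the two oxygens and the only ring hydrogen (C6–H) ends para to C3–OH. The transient stereocentres C1, C2 and C3 disappear on aromatisation, no stereocentre remains, and the new hindered biaryl axis forms as a racemate. Without the nitro group the aryl/alkyl-substituted C1=C2 bond would not react at all, and the main hurdle is steric because C2–C3 joins two fully substituted carbons beside the perpendicular ring B, hence the excess diene, high concentration and heat.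

**Step 14**
Reactants: 21 ring A resorcinol
Product: 22 2-hydroxy-6-[2-(2-methoxyphenyl)ethyl]-3-methyl-5-[2,4,5-trimethoxy-3-methyl-6-(2-phenylethyl)phenyl]cyclohexa-2,5-diene-1,4-dione
Conditions: (KSO3)2NO (3 equiv), aq KH2PO4 buffer, acetone/H2O, rt
Reagents that add atoms: potassium nitrosodisulfonate, [K+].[K+].[O]N(S(=O)(=O)[O-])S(=O)(=O)[O-]
Why: Teuber oxidation: the nitroxyl radical abstracts a phenolic hydrogen and a second equivalent delivers oxygen to the only free ring position C6 (para to C3–OH, ortho to C5–OH), so both modes of attack converge on the same hydroxy-para-quinone, while the fully etherified ring B and the anisole ring have no O–H to start from.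

**Step 15**
Reactants: 22 ring A hydroxyquinone with trimethoxy ring B
Product: 23 2-hydroxy-5-[4-methoxy-5-methyl-3,6-dioxo-2-(2-phenylethyl)cyclohexa-1,4-dien-1-yl]-6-[2-(2-methoxyphenyl)ethyl]-3-methylcyclohexa-2,5-diene-1,4-dione
Conditions: (NH4)2Ce(NO3)6 (2.5 equiv), MeCN/H2O, 0 °C
Reagents that add atoms: water, O
Why: Oxidative demethylation of a para-dimethoxyarene by tetravalent cerium: the trimethoxy ring B is by far the most easily oxidised arene left, water attacks its radical cation at B3 and B6 with loss of methanol, and ring A (already a fully substituted quinone) and the monomethoxy ring stay untouched.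

**Step 16**
Reactants: 23 ring B methoxyquinone
Product: 24 4,4'-dihydroxy-2-[2-(2-methoxyphenyl)ethyl]-5,5'-dimethyl-2'-(2-phenylethyl)-[1,1'-bi(cyclohexa-1,4-dien-1-yl)]-3,3',6,6'-tetrone (target CNP0202346.0)
Conditions: 1 M aq NaOH (5 equiv), MeOH, N2, 0 °C to rt; then 1 M HCl
Reagents that add atoms: sodium hydroxide, [Na+].[OH-]
Why: Saponification of a vinylogous ester by addition–elimination: hydroxide adds at B4 of the methoxyquinone and expels methoxide, the resulting hydroxyquinone anion (like that of ring A) is shielded from further attack by its charge, and the aryl methyl ether is inert to cold dilute base.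

**Compound list**
1 | 3,5-dimethoxy-4-methylbenzaldehyde | COc1cc(C=O)cc(OC)c1C | starting material
2 | diethyl benzylphosphonate | CCOP(=O)(Cc1ccccc1)OCC | starting material
3 | 1,3-dimethoxy-2-methyl-5-[(E)-2-phenylethenyl]benzene | COc1cc(/C=C/c2ccccc2)cc(OC)c1C | intermediate
4 | 1,3-dimethoxy-2-methyl-5-(2-phenylethyl)benzene | COc1cc(CCc2ccccc2)cc(OC)c1C | intermediate
5 | 2-bromo-3,5-dimethoxy-4-methyl-1-(2-phenylethyl)benzene | COc1cc(CCc2ccccc2)c(Br)c(OC)c1C | intermediate
6 | 1,3,4-trimethoxy-2-methyl-5-(2-phenylethyl)benzene | COc1cc(CCc2ccccc2)c(OC)c(OC)c1C | intermediate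
7 | 1-bromo-2,4,5-trimethoxy-3-methyl-6-(2-phenylethyl)benzene | COc1c(Br)c(CCc2ccccc2)c(OC)c(OC)c1C | intermediate
8 | nitromethane | C[N+](=O)[O-] | starting material
9 | 1,2,4-trimethoxy-3-methyl-5-(nitromethyl)-6-(2-phenylethyl)benzene | COc1c(C[N+](=O)[O-])c(CCc2ccccc2)c(OC)c(OC)c1C | intermediate
10 | 3-(2-methoxyphenyl)propanoic acid | COc1ccccc1CCC(=O)O | starting material
11 | 3-(2-methoxyphenyl)propan-1-ol | COc1ccccc1CCCO | intermediate
12 | 3-(2-methoxyphenyl)propanal | COc1ccccc1CCC=O | intermediate
13 | 4-(2-methoxyphenyl)-1-nitro-1-ArB-butan-2-ol (racemic, both diastereomers) | COc1ccccc1CCC(O)C([N+](=O)[O-])c1c(CCc2ccccc2)c(OC)c(OC)c(C)c1OC | intermediate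
14 | methanesulfonate of 13 (not isolated; racemic, both diastereomers) | COc1ccccc1CCC(OS(C)(=O)=O)C([N+](=O)[O-])c1c(CCc2ccccc2)c(OC)c(OC)c(C)c1OC | intermediate
15 | (E)-4-(2-methoxyphenyl)-1-nitro-1-ArB-but-1-ene (nitro trans to the chain) | COc1ccccc1CC/C=C(/[N+](=O)[O-])c1c(CCc2ccccc2)c(OC)c(OC)c(C)c1OC | intermediate
16 | methyl 2-methyl-3-oxobutanoate | CC(=O)C(C)C(=O)OC | starting material
17 | methyl 2-methyl-3-(trimethylsilyloxy)but-2-enoate (E/Z mixture) | COC(=O)C(C)=C(C)O[Si](C)(C)C | intermediate
18 | 1-methoxy-2-methyl-1,3-bis(trimethylsilyloxy)buta-1,3-diene (drawn 1Z; ketene acetal geometry of no consequence) | C=C(O[Si](C)(C)C)/C(C)=C(/OC)O[Si](C)(C)C | intermediate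
19 | cycloadduct: 3-methoxy-2-methyl-4-nitro-4-ArB-5-[2-(2-methoxyphenyl)ethyl]-1,3-bis(trimethylsilyloxy)cyclohex-1-ene (not isolated; racemic, chain trans to nitro, ketal carbon undefined) | COc1ccccc1CC[C@@H]1CC(O[Si](C)(C)C)=C(C)C(OC)(O[Si](C)(C)C)[C@]1([N+](=O)[O-])c1c(CCc2ccccc2)c(OC)c(OC)c(C)c1OC | intermediate
20 | bis(trimethylsilyl) ether of 21 (not isolated) | COc1ccccc1CCc1cc(O[Si](C)(C)C)c(C)c(O[Si](C)(C)C)c1-c1c(CCc2ccccc2)c(OC)c(OC)c(C)c1OC | intermediate
21 | 4-ArB-5-[2-(2-methoxyphenyl)ethyl]-2-methylbenzene-1,3-diol | COc1ccccc1CCc1cc(O)c(C)c(O)c1-c1c(CCc2ccccc2)c(OC)c(OC)c(C)c1OC | intermediate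
22 | 2-hydroxy-6-[2-(2-methoxyphenyl)ethyl]-3-methyl-5-ArB-cyclohexa-2,5-diene-1,4-dione | COc1ccccc1CCC1=C(c2c(CCc3ccccc3)c(OC)c(OC)c(C)c2OC)C(=O)C(C)=C(O)C1=O | intermediate
23 | biquinone with ring A hydroxyquinone and ring B 4-methoxyquinone | COc1ccccc1CCC1=C(C2=C(CCc3ccccc3)C(=O)C(OC)=C(C)C2=O)C(=O)C(C)=C(O)C1=O | intermediate
24 | 4,4'-dihydroxy-2-[2-(2-methoxyphenyl)ethyl]-5,5'-dimethyl-2'-(2-phenylethyl)-[1,1'-bi(cyclohexa-1,4-dien-1-yl)]-3,3',6,6'-tetrone | COc1ccccc1CCC1=C(C2=C(CCc3ccccc3)C(=O)C(O)=C(C)C2=O)C(=O)C(C)=C(O)C1=O | target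

**Total step count:** 16. **Longest linear sequence:** 12 steps (1–6, 9, 10, 13–16).

**Steps most likely to fail**

Step 13.
- What may go wrong:
  - The cycloaddition may stall. Ring B stands perpendicular to the nitroalkene plane and its two ortho groups screen both faces at C2.
  - Meanwhile the diene is slowly lost by silyl migration and by protonation from the nitrous acid that is released.
  - The nitroalkene may also react as the four-atom partner in a hetero-cycloaddition.
  - Desilylation before nitrite has left could reopen C2–C3 by a retro-Claisen path.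
  - Nitrous acid left at the acid stage could nitrosate C6, which is why volatiles are removed first.
- Fallback (stepwise, anionic): it sets out from 15 and 16.
  - Keto ester 16 is doubly deprotonated (NaH, then n-BuLi, THF, 0 °C). Its terminal carbon is added to 15 at −78 °C in a Michael addition.
  - After an NH4Cl quench this gives methyl 5-[2-(2-methoxyphenyl)ethyl]-2-methyl-6-nitro-3-oxo-6-ArB-hexanoate F1, which secures C6–C1 at low temperature.
  - Isolated F1 is then heated with DBU in toluene. The nitronate carbon acylates intramolecularly on the ester (Dieckmann type).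
  - Loss of methanol and nitrite drives aromatisation to 21, where the route is rejoined.

Step 6.
- What may go wrong: oxidative addition and nitronate transfer at the doubly ortho-flanked, very electron-rich bromide may be slow, so hydrodebromination and catalyst decay take over.
- Fallback: it sets out from 6 and bypasses steps 5 and 6.
  - Bromomethylation ((CH2O)n, HBr/AcOH, rt) at the only free position of the trimethoxy ring gives 1-(bromomethyl)-2,4,5-trimethoxy-3-methyl-6-(2-phenylethyl)benzene F2.
  - Kornblum-type displacement with NaNO2 (urea, DMF, −20 °C) converts F2 into 9, where the route is rejoined.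

Step 9.
- What may go wrong: the hindered, stabilised nitronate may add slowly and reversibly, so retro-Henry cleavage and self-aldolisation of the aldehyde win.
- Fallback: it sets out from 7 and 12 and needs no arylnitromethane, so it also covers step 6.
  - Bromine–lithium exchange on 7 (n-BuLi, THF, −78 °C), then B(OiPr)3 and aqueous acid, gives [2,4,5-trimethoxy-3-methyl-6-(2-phenylethyl)phenyl]boronic acid F3.
  - Aldehyde 12 undergoes a Henry addition with BrCH2NO2 (NaI cat., THF) to give 1-bromo-4-(2-methoxyphenyl)-1-nitrobutan-2-ol F4.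
  - MsCl/Et3N converts F4 through its methanesulfonate F5 into 1-[(3Z)-4-bromo-4-nitrobut-3-en-1-yl]-2-methoxybenzene F6.
  - Suzuki–Miyaura coupling of F3 with F6 (Pd(OAc)2, SPhos, K3PO4, toluene, 60 °C) proceeds with retention of alkene geometry and gives 15, where the route is rejoined.

**Further compounds**
F1 | step 13 | methyl 5-[2-(2-methoxyphenyl)ethyl]-2-methyl-6-nitro-3-oxo-6-[2,4,5-trimethoxy-3-methyl-6-(2-phenylethyl)phenyl]hexanoate (diastereomer mixture) | COC(=O)C(C)C(=O)CC(CCc1ccccc1OC)C([N+](=O)[O-])c1c(CCc2ccccc2)c(OC)c(OC)c(C)c1OC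
F2 | step 6 | 1-(bromomethyl)-2,4,5-trimethoxy-3-methyl-6-(2-phenylethyl)benzene | COc1c(CBr)c(CCc2ccccc2)c(OC)c(OC)c1C
F3 | step 9 | [2,4,5-trimethoxy-3-methyl-6-(2-phenylethyl)phenyl]boronic acid | COc1c(B(O)O)c(CCc2ccccc2)c(OC)c(OC)c1C
F4 | step 9 | 1-bromo-4-(2-methoxyphenyl)-1-nitrobutan-2-ol (diastereomer mixture) | COc1ccccc1CCC(O)C(Br)[N+](=O)[O-]
F5 | step 9 | methanesulfonate of F4 (diastereomer mixture) | COc1ccccc1CCC(OS(C)(=O)=O)C(Br)[N+](=O)[O-]
F6 | step 9 | 1-[(3Z)-4-bromo-4-nitrobut-3-en-1-yl]-2-methoxybenzene | COc1ccccc1CC/C=C(/[N+](=O)[O-])Br
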